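Readings and results were computed on assumed constants; scatter was added.

Clock the catalyst when you rank these flasks: Thursday's gives it 2.00 min at 50 °C, fewer than the 5.0 min of Sunday's, Wednesday's and Friday's, and among those Sunday's also feeds in its starting material over 3.0 min. Free catalyst turns starting material into target, with second substrate also in the flask, and you count target at the end.

| setting | summer | midnight | winter | Sunday's | Thursday's | Wednesday's | Friday's |
|---|---|---|---|---|---|---|---|
| starting material | 0.37 M | 0.25 M | 0.55 M | 0.37 M (fed, over 3.0 min) | 0.37 M | 0.37 M | 0.37 M |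
| second substrate | 1 equiv | 1 equiv | 1 equiv | 1.00 equiv | 1.00 equiv (fed, over 3.0 min) | 1.00 equiv | 1.00 equiv (fed, over 3.0 min) |
| free catalyst | 0.5 mol% | 0.5 mol% | 0.5 mol% | 0.5 mol% | 0.5 mol% | 0.5 mol% | 0.5 mol% |
| temperature | 35 °C | 50 °C | 35 °C | 50 °C |  | 50 °C | 50 °C |
| remark | run made earlier | run made earlier | run made earlier | all else is in the flask from the start; the feed brings no volume worth counting | the addition at 30 °C, then warmed to 50 °C; the feed brings no volume worth counting | everything together at the start | all else is in the flask from the start; the feed brings no volume worth counting |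
| time |  |  |  | 5.0 min | 5.0 min | 5.0 min | 5.0 min |

| run | time / min | target / % | starting material / % |
|---|---|---|---|
| summer | 0.500 | 4.8 | 95.3 |
| summer | 0.667 | 5.9 | 94.8 |
| summer | 1.00 | 9.0 | 91.0 |
| summer | 2.00 | 16.0 | 83.6 |
| summer | 3.00 | 22.1 | 76.2 |
| summer | 4.00 | 27.9 | 70.6 |
| summer | 6.00 | 35.4 | 59.2 |
| midnight | 0.333 | 6.7 | 92.9 |
| midnight | 1.00 | 16.9 | 81.0 |
| midnight | 1.50 | 21.5 | 75.0 |
| midnight | 2.50 | 26.2 | 64.9 |
| midnight | 4.00 | 28.2 | 55.5 |
| midnight | 5.00 | 27.6 | 51.5 |
| midnight | 6.00 | 25.9 | 48.7 |
| winter | 1.00 | 10.7 | 89.1 |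
| winter | 1.33 | 13.8 | 86.0 |
| winter | 2.00 | 19.4 | 79.9 |
| winter | 3.00 | 26.7 | 70.8 |
| winter | 5.00 | 39.1 | 56.6 |
| winter | 8.00 | 49.7 | 41.0 |
| winter | 12.0 | 55.0 | 26.6 |

(each reading ± 0.3 percentage points)

1. the flask with the highest amount of target, in percent of the starting material charged ("all alike" if they lie within 1.5 percentage points) (Sunday's / Thursday's / Wednesday's / Friday's / all alike)
2. final target, as a percentage of the starting material charged, in Sunday's
3. final target, as a percentage of the starting material charged, in Thursday's
4. final target, as a percentage of the starting material charged, in Wednesday's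
5. final target, as a percentage of the starting material charged, in Friday's



Start with the per-minute loss of starting material, the log of a ratio of two readings over the time between them (a pseudo-first-order constant). In the winter run at 35 °C it reads 0.109 min⁻¹ early and 0.108 min⁻¹ late, so deep conversion doesn't slow it. In the midnight run at 50 °C, it falls from 0.206 min⁻¹ to 0.0654 min⁻¹. I read that fall as catalyst fading, at 0.264 min⁻¹. Carry one quantity from it: the hot life, the time at 50 °C in which the working share of catalyst falls to 0.5 of what it was, 2.62 min.

Now run Thursday's slowly, as my own reckoning. During the feed at 30 °C I count no fade, since the winter run held steady at a warmer temperature. The summer run, with the same charge at 35 °C, had 22.1% target by 3.00 min, so expect somewhat less here. Then comes the warming. The fade, at 0.264 min⁻¹, is faster than the early midnight constant of 0.206 min⁻¹, so the hot burst is brief. Target can also fall away while hot: the midnight run's target read 28.2% at 4.00 min and 25.9% at 6.00 min, with 48.7% starting material still there. Thursday's reaches 5.0 min after 2.00 min hot, keeping 58.9% of its catalyst, more than the 26.7% of Wednesday's and Friday's. Those two should lie close together. Sunday's feed of 3.0 min outlasts the hot life, so I put it below Wednesday's and put Thursday's on top.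

The forecast names Thursday's, with 25% for Sunday's, 36% for Thursday's, 32% for Wednesday's and 31% for Friday's, saying “the catalyst is preserved at 30 °C”. The flasks give 27.7%, 38.0%, 34.4% and 33.9% in that order, so Thursday's leads Wednesday's by 3.6 percentage points, beyond the margin of 1.5 points.

    second substrate + free catalyst ⇌ catalyst intermediate B (K = 1.42 M⁻¹, k = 4.58 M⁻¹ s⁻¹, Ea = 57.0 kJ mol⁻¹, ΔH = −60.0 kJ mol⁻¹)
    target ⇌ isomer of the product (K = 5.60, k = 0.00331 s⁻¹, Ea = 88.0 kJ mol⁻¹, ΔH = −75.0 kJ mol⁻¹)
    catalyst intermediate A → free catalyst + target (k = 65.2 s⁻¹, Ea = 67.0 kJ mol⁻¹)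
    free catalyst → spent catalyst (k = 0.00531 s⁻¹, Ea = 87.0 kJ mol⁻¹)
    starting material + free catalyst ⇌ catalyst intermediate A (K = 3.74 M⁻¹, k = 3.88 M⁻¹ s⁻¹, Ea = 54.0 kJ mol⁻¹, ΔH = −53.0 kJ mol⁻¹)
    catalyst intermediate B → free catalyst + second product (k = 1.98 s⁻¹, Ea = 82.0 kJ mol⁻¹)
    (constants at 50 °C)

Stop Thursday's at 3.0 min, the neighbouring flask, and the hot clock has not started. That flask holds 19.8% target and 7.64% spent catalyst, so 92.4% of the catalyst is unspent. Apply the hot life for the remaining 2.00 min and 54.4% should stay unspent. Thursday's itself, at 5.00 min, holds 56.3% unspent.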